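## The problem

Asperteretal G2 (12) is an open-chain 2,3-disubstituted succinic acid half-ester. With the chain numbered from the ester carbonyl (C1) to the free acid (C4), C2 carries a 4-hydroxyphenyl ring and C3 a (4-hydroxy-3-prenylphenyl)methyl group. The central C2–C3 bond joins the α-carbons of two carboxyl groups, a 1,4-dicarbonyl relationship that ordinary enolate–carbonyl chemistry does not deliver. Both stereocentres are C–H centres α to a carbonyl; C2–H is also benzylic and by far the more acidic, so neither centre tolerates strong base once it exists. The (2S,3S) pair is the erythro arrangement, that of a cis-anhydride or of the syn-H2 adduct of a maleate. It is the less stable arrangement in any five-membered ring, so equilibration cannot reach it, and with no ring in the target neither centre can reliably direct the other: both must be fixed in one kinetically controlled event. The two carboxyl carbons must end up differentiated (C1 methyl ester, C4 acid), and the prenyl group ortho to a free phenol rules out acid, ozone, osmium, peracids, electrophilic halogen and heterogeneous hydrogenation, hence any plan that unveils a carboxyl from an alkene. The enabling feature is the para-hydroxyl of the C2 aryl ring: the array HO–C4'…C1'–C2(H)(CO2Me) is the aromatised form of the ester-bearing p-quinone methide 8, in which C2 is the exocyclic methide carbon. A carbon nucleophile adding to C2 of 8 makes the C2–C3 bond and returns the free phenol, and C3, taken to the aldehyde level, is the α-carbon of an enamine.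

## Retrosynthesis

**12 ⇐ 11 ⇐ 10 (no skeletal bond cut).** The O–Si bond of the benzyl-ring phenol (11) and the C4–OH bond are taken back, so that C4 appears as the aldehyde of 10. This is preferred to a diacid or diester precursor because C1 (an ester from the outset) and C4 (an aldehyde) differ in oxidation level, so the two carboxyls never have to be told apart; the aldehyde is also the handle for amine catalysis. The silyl ether keeps the o-prenylphenol away from hypochlorite and from the electrophile of the key step. The forward steps must be neither basic nor strongly acidic, so that C2–H and C3–H stay put and the prenylphenol does not cyclise.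

**10 ⇐ 5 + 8 (key cut, C2–C3).** The bond is cut between the α-carbon of aldehyde 5 (reacting as its catalyst-bound enamine 9) and the exocyclic carbon of quinone methide 8. The neighbouring cuts, C3–CH2Ar (benzylation of a succinate enolate) and C2–aryl (arylation), each build one centre next to an existing epimerisable one and need strong base. The polar enolate/α-halo ester version of the same cut controls C3 at best. The quinone methide version sets both centres in one catalyst-controlled event under buffered conditions and delivers the C2 ring as the free phenol. The precursors are two achiral fragments with no stereocentre. The forward reaction must choose one enamine face (C3), one relative topicity (C2, erythro) and C-attack over O- and N-attack on a very reactive electrophile.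

**8 ⇐ 7 ⇐ 6.** The exocyclic C=C of 8 is taken back to the C–Cl bond of chloride 7 (1,6-elimination of HCl through the phenoxide), and that to the C–OH bond of racemic methyl 4-hydroxymandelate 6. Since 8 has no blocking groups and cannot be stored, it is traded for a precursor from which a weak base releases it slowly. The stereocentre of 6 and 7 is erased in planar 8, so the racemate is what is wanted. The forward step needs a leaving group that stays while the phenol is protonated and leaves once it is not.

**5 ⇐ 4 ⇐ 3 ⇐ 1 + 2.** The aldehyde is taken back to methyl ester 4, the silyl ether to phenol 3, and the ring–prenyl bond is cut to commercial phenol ester 1 and prenyl bromide 2. The prenyl group can go on first because no later step uses ozone, heterogeneous hydrogenation or strong acid. Compound 1 already holds the C6–C3 unit, and with its para position occupied only the ortho carbons can be alkylated. The forward steps need C- over O-alkylation of the phenoxide and a reduction that stops at the aldehyde.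

## Roads not taken

**Alternative 1:** (the most obvious) the same C2–C3 bond made by alkylation of a chiral imide enolate (Evans alkylation). The acid corresponding to 4 would be attached to a phenylalanine-derived oxazolidinone to give imide A1; its sodium enolate would be alkylated with the racemic α-bromo arylacetate A2 to give A3, and the auxiliary cleaved with peroxide.
- The auxiliary controls only C3. C2 comes from a racemic, configurationally labile benzylic halide whose enantiomers an open SN2 transition state does not distinguish, so A3 forms as a C2-epimer mixture.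
- C2–H of A3 is more acidic than the α-H of A1, so proton transfer to unreacted enolate stalls the reaction and scrambles C2.
- It costs three extra steps and stoichiometric chirality, and the peroxide cleavage must spare a methyl ester.
- The chosen plan fixes both centres with a catalytic amine and no strong base.

**Alternative 2:** both C–H bonds are cut, giving the target as the syn-dihydro product of a tetrasubstituted Z-alkene. A Perkin-type condensation of an arylacetic acid with the prenylated arylpyruvic acid would give maleic anhydride A4 (the likely biogenetic relative), methanolysis the Z-half-ester A5, and a carboxylate-directed asymmetric hydrogenation on a Ru–diphosphine catalyst the target.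
- Syn addition guarantees erythro, which is why this idea is kept as the fallback.
- The stereocentres are set last, on a substrate as large as the product, by hydrogenation of a tetrasubstituted alkene, whose sense and level of induction cannot be predicted.
- Carboxyl differentiation rests on regioselective opening of an anhydride whose two carbonyls differ little.
- The arylpyruvic acid needs several steps of its own, and the prenyl group must survive H2.

**Alternative 3:** the same enamine of 5 added to the classical acceptor, nitroalkene A6, to give γ-nitroaldehyde A7, followed by Nef-type oxidation of CH2NO2 to the acid and esterification.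
- The relative topicity is wrong. In a nitroalkene the aryl group is the spectator and the future carboxyl is the acceptor chain, so the reliable syn adduct A7 becomes the threo C2 epimer once CH2NO2 is a carboxyl.
- The carboxyl must still be unmasked and the two acids told apart by protecting-group steps.
- In 8 aryl and carboxyl exchange roles at the electrophilic carbon: the same topological preference then gives erythro, with the ester in place and the phenol free.

Key step: step 5

Assumption: racemic methyl 4-hydroxymandelate (6) is taken as a catalogue compound (otherwise one esterification from 4-hydroxymandelic acid); the sense of induction in step 5 is assigned by analogy with enamine additions to nitroalkenes.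

## Route

Step 1
Reactants: 1 methyl 3-(4-hydroxyphenyl)propanoate; 2 1-bromo-3-methylbut-2-ene (prenyl bromide)
Product: 3 methyl 3-[4-hydroxy-3-(3-methylbut-2-en-1-yl)phenyl]propanoate
Conditions: NaH (1.05 equiv), toluene, 0 °C to rt; then 2 (1.1 equiv), rt
Reagents that add atoms: none
Why: Ortho-C-alkylation of a sodium phenoxide in a non-polar solvent, where the tight ion pair delivers the allylic bromide to the ortho carbon; the para position is blocked and the weakly basic phenoxide leaves the ester alone. O-prenyl and bis-prenyl by-products are removed by chromatography.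

Step 2
Reactants: 3 methyl 3-[4-hydroxy-3-(3-methylbut-2-en-1-yl)phenyl]propanoate
Product: 4 methyl 3-[4-(tert-butyldimethylsilyloxy)-3-(3-methylbut-2-en-1-yl)phenyl]propanoate
Conditions: TBSCl, imidazole, DMF, rt
Reagents that add atoms: tert-butyldimethylsilyl chloride, CC(C)(C)[Si](C)(C)Cl
Why: Standard imidazole-mediated silylation of a phenol. The aryl silyl ether masks the o-prenylphenol against O-attack on 8 in step 5 and against hypochlorite in step 6.

Step 3
Reactants: 4 methyl 3-[4-(tert-butyldimethylsilyloxy)-3-(3-methylbut-2-en-1-yl)phenyl]propanoate
Product: 5 3-[4-(tert-butyldimethylsilyloxy)-3-(3-methylbut-2-en-1-yl)phenyl]propanal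
Conditions: DIBAL-H (1.1 equiv), CH2Cl2, −78 °C; MeOH, then aq. Rochelle salt
Reagents that add atoms: none
Why: Partial reduction of a methyl ester by DIBAL-H at low temperature, where the tetrahedral aluminium hemiacetal persists until the quench. The silyl ether and the trisubstituted alkene are inert.

Step 4
Reactants: 6 methyl 2-hydroxy-2-(4-hydroxyphenyl)acetate (racemic methyl 4-hydroxymandelate)
Product: 7 methyl 2-chloro-2-(4-hydroxyphenyl)acetate (racemic)
Conditions: SOCl2 (1.3 equiv), CH2Cl2, 0 °C to rt; evaporate with toluene, use at once
Reagents that add atoms: thionyl chloride, O=S(Cl)Cl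
Why: Chlorodehydroxylation of a benzylic α-hydroxy ester through its chlorosulfite, assisted by the para-hydroxyl. The acidic medium keeps the phenol protonated, so 7 does not yet eliminate to 8; racemic material is wanted because this centre is erased in step 5.

Step 5
Reactants: 5 3-[4-(tert-butyldimethylsilyloxy)-3-(3-methylbut-2-en-1-yl)phenyl]propanal; 7 methyl 2-chloro-2-(4-hydroxyphenyl)acetate (racemic)
Product: 10 methyl (2S,3S)-4-[4-(tert-butyldimethylsilyloxy)-3-(3-methylbut-2-en-1-yl)phenyl]-3-formyl-2-(4-hydroxyphenyl)butanoate, via quinone methide ester 8 (not isolated), via catalyst-bound enamine 9 (not isolated)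
Conditions: (R)-2-[diphenyl(trimethylsilyloxy)methyl]pyrrolidine (20 mol %), 2,6-lutidine (2 equiv), CH2Cl2, 0 °C; 7 (1.3 equiv) added over 4 h
Reagents that add atoms: none
Why: Proposed new method: the closest known reaction types are the aminocatalytic α-alkylation of aldehydes by 1,6-addition to isolable δ-aryl p-quinone methides and the enamine Michael addition to nitroalkenes; new here are the unblocked, ester-bearing quinone methide and its release in the flask. 2,6-Lutidine reversibly deprotonates the phenol of 7 and the phenoxide expels chloride (vinylogous E1cB), so both enantiomers of 7 converge on planar 8, which slow addition keeps at low concentration. The catalyst and 5 give the (E)-s-trans enamine 9, whose carbon attacks the exocyclic methide carbon of 8 (intermolecular 1,6-addition; no ring is closed), driven by rearomatisation to the phenoxide; proton transfer and hydrolysis of the iminium ion release 10 and the amine. C3 is set by the catalyst: the diphenyl(silyloxy)methyl group blocks one enamine face, and by analogy with nitroalkene additions the (R)-catalyst should give 3S. C2 is set by relative topicity: in the synclinal open transition state the acceptor π-system, here the quinoid ring in which the negative charge develops, lies gauche over the enamine towards nitrogen, the methide hydrogen takes the crowded inside position and the ester points away, which corresponds to the erythro (2S,3S) pair, the opposite of the outcome with a nitrostyrene, where the aryl group is the spectator. The step needs C-attack to win over attack by chloride, phenoxide oxygen and the amine nitrogen; those adducts all keep a leaving group para to a phenol and can revert to 8, whereas the C–C adduct cannot, so the enamine drains the equilibrium. The lutidine/lutidinium buffer and the slow enamine formation of an α-branched aldehyde should protect both new centres, and 10 is filtered through silica and oxidised without storage.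

Step 6
Reactants: 10 methyl (2S,3S)-4-[4-(tert-butyldimethylsilyloxy)-3-(3-methylbut-2-en-1-yl)phenyl]-3-formyl-2-(4-hydroxyphenyl)butanoate
Product: 11 (2S,3S)-2-{[4-(tert-butyldimethylsilyloxy)-3-(3-methylbut-2-en-1-yl)phenyl]methyl}-3-(4-hydroxyphenyl)-4-methoxy-4-oxobutanoic acid
Conditions: NaClO2, NaH2PO4, 2-methyl-2-butene (large excess), t-BuOH/H2O, 0 °C to rt
Reagents that add atoms: sodium chlorite, [Na+].[O-]Cl=O
Why: Pinnick oxidation: chlorous acid adds to the aldehyde and fragments to the acid in a weakly acidic buffer in which neither C2–H nor C3–H enolises. The excess of 2-methyl-2-butene consumes hypochlorous acid before it can chlorinate the free phenol or the prenyl group.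

Step 7
Reactants: 11 (2S,3S)-2-{[4-(tert-butyldimethylsilyloxy)-3-(3-methylbut-2-en-1-yl)phenyl]methyl}-3-(4-hydroxyphenyl)-4-methoxy-4-oxobutanoic acid
Product: 12 (2S,3S)-2-{[4-hydroxy-3-(3-methylbut-2-en-1-yl)phenyl]methyl}-3-(4-hydroxyphenyl)-4-methoxy-4-oxobutanoic acid (Asperteretal G2)
Conditions: KHF2 (3 equiv), MeOH, rt
Reagents that add atoms: none
Why: Bifluoride cleavage of an aryl silyl ether, selective for phenolic silyl ethers and only weakly acidic. The methyl ester, the prenylphenol and both stereocentres should be untouched.

## Compound list

1 | methyl 3-(4-hydroxyphenyl)propanoate | COC(=O)CCc1ccc(O)cc1 | starting material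
2 | 1-bromo-3-methylbut-2-ene (prenyl bromide) | CC(C)=CCBr | starting material
3 | methyl 3-[4-hydroxy-3-(3-methylbut-2-en-1-yl)phenyl]propanoate | COC(=O)CCc1ccc(O)c(CC=C(C)C)c1 | intermediate
4 | methyl 3-[4-(tert-butyldimethylsilyloxy)-3-(3-methylbut-2-en-1-yl)phenyl]propanoate | COC(=O)CCc1ccc(O[Si](C)(C)C(C)(C)C)c(CC=C(C)C)c1 | intermediate
5 | 3-[4-(tert-butyldimethylsilyloxy)-3-(3-methylbut-2-en-1-yl)phenyl]propanal | O=CCCc1ccc(O[Si](C)(C)C(C)(C)C)c(CC=C(C)C)c1 | intermediate
6 | methyl 2-hydroxy-2-(4-hydroxyphenyl)acetate (racemic) | COC(=O)C(O)c1ccc(O)cc1 | starting material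
7 | methyl 2-chloro-2-(4-hydroxyphenyl)acetate (racemic) | COC(=O)C(Cl)c1ccc(O)cc1 | intermediate
8 | methyl 2-(4-oxocyclohexa-2,5-dien-1-ylidene)acetate (formed in the flask) | COC(=O)C=C1C=CC(=O)C=C1 | intermediate
9 | (2R)-1-[(1E)-3-{4-(tert-butyldimethylsilyloxy)-3-(3-methylbut-2-en-1-yl)phenyl}prop-1-en-1-yl]-2-[diphenyl(trimethylsilyloxy)methyl]pyrrolidine (formed in the flask) | C[Si](C)(C)OC(c1ccccc1)(c1ccccc1)[C@H]1CCCN1/C=C/Cc1ccc(O[Si](C)(C)C(C)(C)C)c(CC=C(C)C)c1 | intermediate
10 | methyl (2S,3S)-4-[4-(tert-butyldimethylsilyloxy)-3-(3-methylbut-2-en-1-yl)phenyl]-3-formyl-2-(4-hydroxyphenyl)butanoate | COC(=O)[C@H](c1ccc(O)cc1)[C@H](Cc1ccc(O[Si](C)(C)C(C)(C)C)c(CC=C(C)C)c1)C=O | intermediate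
11 | (2S,3S)-2-{[4-(tert-butyldimethylsilyloxy)-3-(3-methylbut-2-en-1-yl)phenyl]methyl}-3-(4-hydroxyphenyl)-4-methoxy-4-oxobutanoic acid | COC(=O)[C@H](c1ccc(O)cc1)[C@H](Cc1ccc(O[Si](C)(C)C(C)(C)C)c(CC=C(C)C)c1)C(=O)O | intermediate
12 | (2S,3S)-2-{[4-hydroxy-3-(3-methylbut-2-en-1-yl)phenyl]methyl}-3-(4-hydroxyphenyl)-4-methoxy-4-oxobutanoic acid (Asperteretal G2) | COC(=O)[C@H](c1ccc(O)cc1)[C@H](Cc1ccc(O)c(CC=C(C)C)c1)C(=O)O | target

## Step count and risks

Total step count: 7. Longest linear sequence: 6 (steps 1, 2, 3, 5, 6, 7); step 4 is a one-step side branch.

**Step 5 (key step, Proposed new method).**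
- Most likely failure: capture of 8 by heteroatom nucleophiles (catalyst nitrogen, phenoxide oxygen, adventitious water) or by itself outruns C-attack by the enamine, giving oligomers and sequestered catalyst.
- Second failure: insufficient control of the relative topicity at C2, because the ester rather than the quinoid ring may take the synclinal position.
- Fallback (known chemistry; sets out from 5, returns at 11): the two C–H bonds are made last by syn-hydrogenation instead of making the C2–C3 bond stereoselectively.
  - Amine-mediated aldol condensation of 5 with commercial 2-(4-hydroxyphenyl)-2-oxoacetic acid (morpholine, AcOH, dioxane, warm; 5 added slowly to suppress self-condensation) should give, after dehydration and ring closure of the Z-aldehyde acid, 5-hydroxy-3-(4-hydroxyphenyl)-4-{[4-(tert-butyldimethylsilyloxy)-3-(3-methylbut-2-en-1-yl)phenyl]methyl}furan-2(5H)-one F1, whose ring locks the Z geometry.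
  - O-alkylation of its open-chain carboxylate (MeI, KHCO3, DMF; bicarbonate does not deprotonate the phenol) gives methyl (2Z)-4-[4-(tert-butyldimethylsilyloxy)-3-(3-methylbut-2-en-1-yl)phenyl]-3-formyl-2-(4-hydroxyphenyl)but-2-enoate F2.
  - Pinnick oxidation gives (2Z)-2-{[4-(tert-butyldimethylsilyloxy)-3-(3-methylbut-2-en-1-yl)phenyl]methyl}-3-(4-hydroxyphenyl)-4-methoxy-4-oxobut-2-enoic acid F3.
  - Carboxylate-directed hydrogenation of F3 on a Ru(II)–BINAP dicarboxylate catalyst (H2 under pressure, MeOH) adds both hydrogens to one face of the tetrasubstituted alkene. This can only give the erythro pair, and so 11 or its enantiomer according to the ligand antipode. This catalyst class reduces carboxylate-bound alkenes and leaves isolated trisubstituted alkenes such as the prenyl group alone.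

**Step 4.**
- Most likely failure: premature loss of HCl from 7 during concentration or storage, with self-condensation through 8.
- Fallback (sets out from 6, returns at 8): the crude chlorination mixture (7, not concentrated) is quenched with trimethylamine in THF. This should precipitate [1-(4-hydroxyphenyl)-2-methoxy-2-oxoethyl]trimethylammonium chloride F4, a storable crystalline reservoir that releases 8 and the neutral amine under the base of step 5 (the quaternary-ammonium route to quinone methides), so the labile chloride never has to be isolated.

**Step 1.**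
- Most likely failure: competing O-alkylation and double C-prenylation of the phenoxide, lowering the yield of 3.
- Fallback (sets out from 1, returns at 4): ortho-bromination (NBS, cat. p-TsOH, MeOH) to methyl 3-(3-bromo-4-hydroxyphenyl)propanoate F5; silylation to methyl 3-[3-bromo-4-(tert-butyldimethylsilyloxy)phenyl]propanoate F6; then Suzuki–Miyaura coupling with commercial prenylboronic acid pinacol ester under a Pd/biarylphosphine catalyst selective for the linear allyl terminus (K3PO4) gives 4.

**Step 6.**
- Most likely failure: electrophilic chlorination of the free phenol ring or of the prenyl alkene by hypochlorite that escapes the scavenger; epimerisation at C3 if 10 is stored before oxidation.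
- Fallback (sets out from 10, returns at 12): the free phenol is silylated first (TBSOTf, 2,6-lutidine, −78 °C) to methyl (2S,3S)-4-[4-(tert-butyldimethylsilyloxy)-3-(3-methylbut-2-en-1-yl)phenyl]-2-[4-(tert-butyldimethylsilyloxy)phenyl]-3-formylbutanoate F7. Pinnick oxidation then gives (2S,3S)-2-{[4-(tert-butyldimethylsilyloxy)-3-(3-methylbut-2-en-1-yl)phenyl]methyl}-3-[4-(tert-butyldimethylsilyloxy)phenyl]-4-methoxy-4-oxobutanoic acid F8, and KHF2 in MeOH removes both silyl groups to give 12.

## Further compounds

F1 | step 5 | 5-hydroxy-3-(4-hydroxyphenyl)-4-{[4-(tert-butyldimethylsilyloxy)-3-(3-methylbut-2-en-1-yl)phenyl]methyl}furan-2(5H)-one (racemic at C5) | O=C1OC(O)C(Cc2ccc(O[Si](C)(C)C(C)(C)C)c(CC=C(C)C)c2)=C1c1ccc(O)cc1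
F2 | step 5 | methyl (2Z)-4-[4-(tert-butyldimethylsilyloxy)-3-(3-methylbut-2-en-1-yl)phenyl]-3-formyl-2-(4-hydroxyphenyl)but-2-enoate | COC(=O)/C(c1ccc(O)cc1)=C(\C=O)Cc1ccc(O[Si](C)(C)C(C)(C)C)c(CC=C(C)C)c1
F3 | step 5 | (2Z)-2-{[4-(tert-butyldimethylsilyloxy)-3-(3-methylbut-2-en-1-yl)phenyl]methyl}-3-(4-hydroxyphenyl)-4-methoxy-4-oxobut-2-enoic acid | COC(=O)/C(c1ccc(O)cc1)=C(\C(=O)O)Cc1ccc(O[Si](C)(C)C(C)(C)C)c(CC=C(C)C)c1
F4 | step 4 | [1-(4-hydroxyphenyl)-2-methoxy-2-oxoethyl]trimethylammonium chloride (racemic) | COC(=O)C(c1ccc(O)cc1)[N+](C)(C)C.[Cl-]
F5 | step 1 | methyl 3-(3-bromo-4-hydroxyphenyl)propanoate | COC(=O)CCc1ccc(O)c(Br)c1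
F6 | step 1 | methyl 3-[3-bromo-4-(tert-butyldimethylsilyloxy)phenyl]propanoate | COC(=O)CCc1ccc(O[Si](C)(C)C(C)(C)C)c(Br)c1
F7 | step 6 | methyl (2S,3S)-4-[4-(tert-butyldimethylsilyloxy)-3-(3-methylbut-2-en-1-yl)phenyl]-2-[4-(tert-butyldimethylsilyloxy)phenyl]-3-formylbutanoate | COC(=O)[C@H](c1ccc(O[Si](C)(C)C(C)(C)C)cc1)[C@H](Cc1ccc(O[Si](C)(C)C(C)(C)C)c(CC=C(C)C)c1)C=O
F8 | step 6 | (2S,3S)-2-{[4-(tert-butyldimethylsilyloxy)-3-(3-methylbut-2-en-1-yl)phenyl]methyl}-3-[4-(tert-butyldimethylsilyloxy)phenyl]-4-methoxy-4-oxobutanoic acid | COC(=O)[C@H](c1ccc(O[Si](C)(C)C(C)(C)C)cc1)[C@H](Cc1ccc(O[Si](C)(C)C(C)(C)C)c(CC=C(C)C)c1)C(=O)O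
A1 | alternative 1 | (4R)-4-benzyl-3-{3-[4-(tert-butyldimethylsilyloxy)-3-(3-methylbut-2-en-1-yl)phenyl]propanoyl}-1,3-oxazolidin-2-one | O=C(CCc1ccc(O[Si](C)(C)C(C)(C)C)c(CC=C(C)C)c1)N1[C@H](Cc2ccccc2)COC1=O
A2 | alternative 1 | methyl 2-bromo-2-[4-(tert-butyldimethylsilyloxy)phenyl]acetate (racemic) | COC(=O)C(Br)c1ccc(O[Si](C)(C)C(C)(C)C)cc1
A3 | alternative 1 | methyl (2RS,3S)-4-[(4R)-4-benzyl-2-oxo-1,3-oxazolidin-3-yl]-3-{[4-(tert-butyldimethylsilyloxy)-3-(3-methylbut-2-en-1-yl)phenyl]methyl}-2-[4-(tert-butyldimethylsilyloxy)phenyl]-4-oxobutanoate (C2 epimers) | COC(=O)C(c1ccc(O[Si](C)(C)C(C)(C)C)cc1)[C@H](Cc1ccc(O[Si](C)(C)C(C)(C)C)c(CC=C(C)C)c1)C(=O)N1[C@H](Cc2ccccc2)COC1=O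
A4 | alternative 2 | 3-(4-hydroxyphenyl)-4-{[4-hydroxy-3-(3-methylbut-2-en-1-yl)phenyl]methyl}furan-2,5-dione | O=C1OC(=O)C(Cc2ccc(O)c(CC=C(C)C)c2)=C1c1ccc(O)cc1
A5 | alternative 2 | (2Z)-2-{[4-hydroxy-3-(3-methylbut-2-en-1-yl)phenyl]methyl}-3-(4-hydroxyphenyl)-4-methoxy-4-oxobut-2-enoic acid | COC(=O)/C(c1ccc(O)cc1)=C(\C(=O)O)Cc1ccc(O)c(CC=C(C)C)c1
A6 | alternative 3 | tert-butyldimethyl{4-[(E)-2-nitroethenyl]phenoxy}silane | CC(C)(C)[Si](C)(C)Oc1ccc(/C=C/[N+](=O)[O-])cc1
A7 | alternative 3 | (2S,3R)-2-{[4-(tert-butyldimethylsilyloxy)-3-(3-methylbut-2-en-1-yl)phenyl]methyl}-3-[4-(tert-butyldimethylsilyloxy)phenyl]-4-nitrobutanal | O=C[C@@H](Cc1ccc(O[Si](C)(C)C(C)(C)C)c(CC=C(C)C)c1)[C@@H](C[N+](=O)[O-])c1ccc(O[Si](C)(C)C(C)(C)C)cc1
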